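**Plan**

1. Retrosynthesis: the three phenol MOM ethers and the two aryl carbonyls (formyl, isovaleryl; two directed ortho-lithiations) come off first; the isopropenyl group is traced back to a C7 nitrile and the C4 carbinol to a C4 ketone.
2. Ring B is then cut at C5–C6 and C7–C8. Its C6–C7 edge is acrylonitrile, C5 is the α-carbon of the C4 ketone, and C8 is the end of an iodoethyl arm on quaternary C10, so one Michael addition/ring-closing alkylation can make both bonds.
3. The annulation precursor, a regiodefined C4–C5 silyl enol ether, comes from anti vinyl-copper addition to (S)-3-methyl-4-(arylmethyl)cyclohex-2-enone, then hydroboration and iodination.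
4. Forward order: arylpropanal → ring A (organocatalytic Michael/aldol condensation) → C10 → ring B (key step) → C4 carbinol → C7 acetyl → isopropenyl → arene acylations → deprotection; the arene is bought as phloroglucinol.
5. Stereochemistry: C1 from the (S)-prolinol catalyst; C10 anti to the C1 substituent; C5 by equilibration through the C4 ketone (trans-fused); C4 by oxygen trapping on the α face; C7 by epimerization of the acetyl group to equatorial.

Key step: step 8

Remark: locants follow the eudesmane skeleton (C1 carries the arylmethyl carbon C16, C4 is the carbinol carbon, C5 and C10 are the ring-fusion atoms, C7 carries the isopropenyl group; ring A = C1–C5 and C10, ring B = C5–C10); α/β mean the face opposite to/the same as the C10 methyl. Compounds 20–24 are expected as C7 nitrile epimers (the equatorial 7β epimer is drawn); they converge at 26.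

**Step 1**
Reactants: 1 phloroglucinol
Product: 2 1,3,5-tris(methoxymethoxy)benzene
Conditions: MOMCl, i-Pr2NEt, CH2Cl2, 0 → 23 °C
Reagents that add atoms: chloromethyl methyl ether, COCCl
Why: Threefold O-alkylation of the phenol (Williamson-type ether formation) installs base-stable, ortho-directing, acid-labile MOM ethers, and no stereocenter is formed.

**Step 2**
Reactants: 2 1,3,5-tris(methoxymethoxy)benzene; 3 acrolein
Product: 7 3-[2,4,6-tris(methoxymethoxy)phenyl]propanal, via aryllithium 4 (not isolated), via aryl Grignard reagent 5 (not isolated), via silyl enol ether 6 (not isolated)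
Conditions: n-BuLi, THF, 0 °C; MgBr2·OEt2; CuBr·SMe2 (10 mol %), TMSCl, HMPA, acrolein, −78 °C; aq citric acid, 0 °C
Reagents that add atoms: none
Why: Directed ortho-lithiation between two OMOM groups, transmetalation to magnesium and copper-catalysed, chlorosilane-accelerated conjugate addition to the enal give the aldehyde as its silyl enol ether, which mild acid hydrolyses, and no stereocenter is formed.

**Step 3**
Reactants: 7 3-[2,4,6-tris(methoxymethoxy)phenyl]propanal; 8 methyl vinyl ketone
Product: 10 (4S)-4-{[2,4,6-tris(methoxymethoxy)phenyl]methyl}cyclohex-2-en-1-one, via keto aldehyde 9 (not isolated)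
Conditions: (S)-2-[diphenyl(trimethylsilyloxy)methyl]pyrrolidine (10 mol %), ethyl 3,4-dihydroxybenzoate (20 mol %), neat, 4 °C; then LiOH·H2O (catalytic), i-PrOH, 23 °C
Reagents that add atoms: none
Why: Enamine-catalysed Michael addition of the aldehyde to the enone followed by intramolecular aldol condensation (organocatalytic Robinson-type annulation) builds ring A, the (S)-catalyst shielding one face of the (E)-enamine so that the future C1 is formed as (S).

**Step 4**
Reactants: 10 (4S)-4-{[2,4,6-tris(methoxymethoxy)phenyl]methyl}cyclohex-2-en-1-one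
Product: 12 (4S)-3-methyl-4-{[2,4,6-tris(methoxymethoxy)phenyl]methyl}cyclohex-2-en-1-one, via lithium enolate 11 (not isolated)
Conditions: Me2CuLi (from MeLi, CuI), Et2O, −78 °C; then PhS(Cl)=N-t-Bu, THF, −78 → 23 °C
Reagents that add atoms: lithium dimethylcuprate, [Li+].C[Cu-]C
Why: Cuprate 1,4-addition followed in the same flask by dehydrogenation of the enolate with the sulfinimidoyl chloride (α-sulfenylation and syn-elimination) returns the enone with the future C10 methyl in place, C1 being untouched and the transient C10 center destroyed.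

**Step 5**
Reactants: 12 (4S)-3-methyl-4-{[2,4,6-tris(methoxymethoxy)phenyl]methyl}cyclohex-2-en-1-one
Product: 13 triethyl{[(3S,4S)-3-ethenyl-3-methyl-4-{[2,4,6-tris(methoxymethoxy)phenyl]methyl}cyclohex-1-en-1-yl]oxy}silane
Conditions: CH2=CHMgBr, CuBr·SMe2 (20 mol %), TESCl, HMPA, THF, −78 → −40 °C; Et3N
Reagents that add atoms: vinylmagnesium bromide, C=C[Mg]Br; chlorotriethylsilane, CC[Si](Cl)(CC)CC
Why: Copper-catalysed, chlorosilane-accelerated conjugate addition creates quaternary C10 with the vinyl group anti to the pseudoaxial C1 arylmethyl group (methyl therefore cis to it), and O-silylation fixes the enolate on the C4–C5 side.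

**Step 6**
Reactants: 13 triethylsilyl enol ether with the C10 vinyl group
Product: 15 2-[(1S,6S)-1-methyl-3-(triethylsilyloxy)-6-{[2,4,6-tris(methoxymethoxy)phenyl]methyl}cyclohex-2-en-1-yl]ethan-1-ol, via alkylborane 14 (not isolated)
Conditions: 9-BBN, THF, 0 → 23 °C; then NaBO3·4H2O, H2O, 23 °C
Reagents that add atoms: sodium perborate, [Na+].[O-]OB=O
Why: Anti-Markovnikov hydroboration–oxidation of the monosubstituted alkene, in which the bulky borane leaves the hindered trisubstituted silyl enol ether alone and perborate is mild enough to keep it, forms no stereocenter.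

**Step 7**
Reactants: 15 primary alcohol
Product: 16 triethyl{[(3S,4S)-3-(2-iodoethyl)-3-methyl-4-{[2,4,6-tris(methoxymethoxy)phenyl]methyl}cyclohex-1-en-1-yl]oxy}silane
Conditions: I2, PPh3, imidazole, CH2Cl2, 0 °C
Reagents that add atoms: iodine, II
Why: Appel-type iodination of the primary alcohol under imidazole buffering leaves the silyl enol ether and MOM ethers intact and provides the electrophilic C8 terminus without touching a stereocenter.

**Step 8**
Reactants: 16 iodoethyl silyl enol ether; 17 acrylonitrile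
Product: 21 (2R,4aS,5S,8aR)-4a-methyl-8-oxo-5-{[2,4,6-tris(methoxymethoxy)phenyl]methyl}decahydronaphthalene-2-carbonitrile (trans-fused keto nitrile), via sulfonium enolate 18 (not isolated), via cyano carbanion 19 (not isolated), via cis-fused keto nitrile 20 (not isolated)
Conditions: TASF [(Me2N)3S+ Me3SiF2−] (1.1 equiv), acrylonitrile (1.3 equiv), THF, −78 → 0 °C; then NaOMe (catalytic), MeOH, 23 °C
Reagents that add atoms: none
Why: Fluoride cleaves the Si–O bond of 16 to the naked, regiodefined C4–C5 enolate 18, which adds through C5 to the β-carbon of acrylonitrile (C5–C6), and the resulting α-cyano carbanion 19 displaces the primary iodide on the C10 arm (C7–C8), so ring B closes by a 6-exo-tet alkylation and both bonds arise in one flask. The closest known reaction type is the Michael-initiated ring closure (Michael addition/intramolecular alkylation, an anionic formal [4+2] annulation). C5 is set first under kinetic control by axial attack anti to the pseudoaxial C10 methyl, which should give the cis-fused ketone 20, and is then corrected by methoxide equilibration through the C4 enolate to the trans-fused 21, expected to be the more stable isomer because the arylmethyl group, the nitrile and both ring-fusion bonds are equatorial. C7 is not controlled here, because it becomes epimerizable and is set in step 11. The step needs C5 rather than C3 regiochemistry, secured by the silyl enol ether inherited from the conjugate addition, and Michael addition rather than self-alkylation of the enolate, secured because O-alkylation would give a bridgehead enol ether and four-ring closure is slow beside addition to the acrylonitrile already present. The carbanion must cyclize faster than it takes a proton from C3, for which the iodide leaving group, the sulfonium counter-ion and the low temperature are chosen.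

**Step 9**
Reactants: 21 trans-fused keto nitrile
Product: 22 (2R,4aS,5S,8aS)-4a-methyl-8-methylidene-5-{[2,4,6-tris(methoxymethoxy)phenyl]methyl}decahydronaphthalene-2-carbonitrile
Conditions: Ph3PCH3Br, KOt-Bu, toluene, 80 °C
Reagents that add atoms: methyltriphenylphosphonium bromide, C[P+](c1ccccc1)(c1ccccc1)c1ccccc1.[Br-]
Why: Wittig methylenation of the hindered C4 ketone gives the exocyclic alkene while nitrile and MOM ethers are inert, and the ring fusion is already the thermodynamic one so the basic ylide cannot erode it.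

**Step 10**
Reactants: 22 exocyclic alkene
Product: 24 (2R,4aS,5S,8R,8aR)-8-hydroxy-4a,8-dimethyl-5-{[2,4,6-tris(methoxymethoxy)phenyl]methyl}decahydronaphthalene-2-carbonitrile, via hydroperoxide 23 (not isolated)
Conditions: Mn(dpm)3 (10 mol %; dpm = 2,2,6,6-tetramethylheptane-3,5-dionate), PhSiH3, O2 (1 atm), i-PrOH/CH2Cl2, 0 °C; then PPh3, 23 °C
Reagents that add atoms: dioxygen, O=O
Why: Mukaiyama hydration (hydrogen-atom transfer to the CH2 terminus, oxygen trapping of the tertiary C4 radical, reduction of the hydroperoxide) gives the Markovnikov alcohol, oxygen entering from the equatorial α face because the axial β face is blocked by the 1,3-diaxial C10 methyl, hence 4α-OH and 4β-CH3.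

**Step 11**
Reactants: 24 hydroxy nitrile
Product: 26 1-[(2R,4aS,5S,8R,8aR)-8-hydroxy-4a,8-dimethyl-5-{[2,4,6-tris(methoxymethoxy)phenyl]methyl}decahydronaphthalen-2-yl]ethan-1-one, via lithium ketimide 25 (not isolated)
Conditions: MeLi (4 equiv), Et2O, 0 → 23 °C; aq HCl to pH 3, THF, 0 °C; then NaOMe (catalytic), MeOH, 23 °C
Reagents that add atoms: methyllithium, [Li]C; water, O
Why: Organolithium addition to the nitrile stops at the N-lithio ketimine, which mild acid hydrolyses to the methyl ketone, and methoxide then epimerizes C7 to the equatorial 7β-acetyl isomer so that both nitrile epimers converge.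

**Step 12**
Reactants: 26 hydroxy methyl ketone
Product: 27 (1R,4S,4aS,7R,8aR)-1,4a-dimethyl-7-(prop-1-en-2-yl)-4-{[2,4,6-tris(methoxymethoxy)phenyl]methyl}decahydronaphthalen-1-ol
Conditions: Ph3PCH3Br, KOt-Bu, THF, 0 → 50 °C
Reagents that add atoms: methyltriphenylphosphonium bromide, C[P+](c1ccccc1)(c1ccccc1)c1ccccc1.[Br-]
Why: Wittig methylenation of the methyl ketone installs the isopropenyl group, the tertiary alcohol being carried as its alkoxide and C7 remaining equatorial.

**Step 13**
Reactants: 27 isopropenyl carbinol; 28 N-methoxy-N,3-dimethylbutanamide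
Product: 32 3-{[(1S,4R,4aR,6R,8aS)-4-hydroxy-4,8a-dimethyl-6-(prop-1-en-2-yl)decahydronaphthalen-1-yl]methyl}-2,4,6-tris(methoxymethoxy)-5-(3-methylbutanoyl)benzaldehyde, via aryllithium 29 (not isolated), via lithium hemiaminal 30 (not isolated), via second aryllithium 31 (not isolated)
Conditions: n-BuLi (2.1 equiv), TMEDA, THF, 0 °C; DMF, −78 °C; n-BuLi (1.3 equiv), −78 → −20 °C; 28, −78 → 0 °C; aq NH4Cl
Reagents that add atoms: N,N-dimethylformamide, CN(C)C=O
Why: Two directed ortho-lithiations, each between two OMOM groups, are run in sequence, the DMF adduct persisting as a lithium α-amino alkoxide that masks the aldehyde while the last ring position is lithiated and acylated by the N-methoxy-N-methyl amide (which cannot over-add), and work-up releases aldehyde and ketone.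

**Step 14**
Reactants: 32 tris-MOM ether
Product: 33 2,4,6-trihydroxy-3-{[(1S,4R,4aR,6R,8aS)-4-hydroxy-4,8a-dimethyl-6-(prop-1-en-2-yl)decahydronaphthalen-1-yl]methyl}-5-(3-methylbutanoyl)benzaldehyde
Conditions: p-TsOH·H2O (0.3 equiv), MeOH, 23 → 40 °C
Reagents that add atoms: none
Why: Acid-catalysed acetal exchange removes the three MOM ethers, each activated by an ortho carbonyl group, under conditions mild enough for the tertiary alcohol and the isopropenyl group, and no stereocenter is touched.

**Compound list**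

1 | phloroglucinol (benzene-1,3,5-triol) | Oc1cc(O)cc(O)c1 | starting material
2 | 1,3,5-tris(methoxymethoxy)benzene | COCOc1cc(OCOC)cc(OCOC)c1 | intermediate
3 | acrolein (prop-2-enal) | C=CC=O | starting material
4 | [2,4,6-tris(methoxymethoxy)phenyl]lithium | [Li]c1c(OCOC)cc(OCOC)cc1OCOC | intermediate
5 | [2,4,6-tris(methoxymethoxy)phenyl]magnesium bromide | Br[Mg]c1c(OCOC)cc(OCOC)cc1OCOC | intermediate
6 | (E)-trimethyl({3-[2,4,6-tris(methoxymethoxy)phenyl]prop-1-en-1-yl}oxy)silane | C[Si](C)(C)O/C=C/Cc1c(OCOC)cc(OCOC)cc1OCOC | intermediate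
7 | 3-[2,4,6-tris(methoxymethoxy)phenyl]propanal | O=CCCc1c(OCOC)cc(OCOC)cc1OCOC | intermediate
8 | methyl vinyl ketone (but-3-en-2-one) | CC(=O)C=C | starting material
9 | (2S)-5-oxo-2-{[2,4,6-tris(methoxymethoxy)phenyl]methyl}hexanal | O=C[C@H](Cc1c(OCOC)cc(OCOC)cc1OCOC)CCC(C)=O | intermediate
10 | (4S)-4-{[2,4,6-tris(methoxymethoxy)phenyl]methyl}cyclohex-2-en-1-one | O=C1C=C[C@H](Cc2c(OCOC)cc(OCOC)cc2OCOC)CC1 | intermediate
11 | lithium (3S,4S)-3-methyl-4-{[2,4,6-tris(methoxymethoxy)phenyl]methyl}cyclohex-1-en-1-olate (methyl trans to arylmethyl) | [Li]OC1=C[C@@H](C)[C@H](Cc2c(OCOC)cc(OCOC)cc2OCOC)CC1 | intermediate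
12 | (4S)-3-methyl-4-{[2,4,6-tris(methoxymethoxy)phenyl]methyl}cyclohex-2-en-1-one | O=C1C=C(C)[C@H](Cc2c(OCOC)cc(OCOC)cc2OCOC)CC1 | intermediate
13 | triethyl{[(3S,4S)-3-ethenyl-3-methyl-4-{[2,4,6-tris(methoxymethoxy)phenyl]methyl}cyclohex-1-en-1-yl]oxy}silane (vinyl trans to arylmethyl) | C=C[C@@]1(C)[C@H](Cc2c(OCOC)cc(OCOC)cc2OCOC)CCC(O[Si](CC)(CC)CC)=C1 | intermediate
14 | 9-{2-[(1S,6S)-1-methyl-3-(triethylsilyloxy)-6-{[2,4,6-tris(methoxymethoxy)phenyl]methyl}cyclohex-2-en-1-yl]ethyl}-9-borabicyclo[3.3.1]nonane | B1(CC[C@@]2(C)[C@H](Cc3c(OCOC)cc(OCOC)cc3OCOC)CCC(O[Si](CC)(CC)CC)=C2)C2CCCC1CCC2 | intermediate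
15 | 2-[(1S,6S)-1-methyl-3-(triethylsilyloxy)-6-{[2,4,6-tris(methoxymethoxy)phenyl]methyl}cyclohex-2-en-1-yl]ethan-1-ol | OCC[C@@]1(C)[C@H](Cc2c(OCOC)cc(OCOC)cc2OCOC)CCC(O[Si](CC)(CC)CC)=C1 | intermediate
16 | triethyl{[(3S,4S)-3-(2-iodoethyl)-3-methyl-4-{[2,4,6-tris(methoxymethoxy)phenyl]methyl}cyclohex-1-en-1-yl]oxy}silane | ICC[C@@]1(C)[C@H](Cc2c(OCOC)cc(OCOC)cc2OCOC)CCC(O[Si](CC)(CC)CC)=C1 | intermediate
17 | acrylonitrile (prop-2-enenitrile) | C=CC#N | starting material
18 | tris(dimethylamino)sulfonium (3S,4S)-3-(2-iodoethyl)-3-methyl-4-{[2,4,6-tris(methoxymethoxy)phenyl]methyl}cyclohex-1-en-1-olate | ICC[C@@]1(C)[C@H](Cc2c(OCOC)cc(OCOC)cc2OCOC)CCC([O-])=C1.CN(C)[S+](N(C)C)N(C)C | intermediate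
19 | tris(dimethylamino)sulfonium 1-cyano-2-[(1S,2S,3S)-2-(2-iodoethyl)-2-methyl-6-oxo-3-{[2,4,6-tris(methoxymethoxy)phenyl]methyl}cyclohexyl]ethan-1-ide (new C5 substituent anti to the C10 methyl) | ICC[C@@]1(C)[C@H](Cc2c(OCOC)cc(OCOC)cc2OCOC)CCC(=O)[C@H]1C[CH-]C#N.CN(C)[S+](N(C)C)N(C)C | intermediate
20 | (2R,4aS,5S,8aS)-4a-methyl-8-oxo-5-{[2,4,6-tris(methoxymethoxy)phenyl]methyl}decahydronaphthalene-2-carbonitrile (cis-fused, 5β-H; 7β-nitrile drawn) | N#C[C@@H]1CC[C@@]2(C)[C@H](Cc3c(OCOC)cc(OCOC)cc3OCOC)CCC(=O)[C@H]2C1 | intermediate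
21 | (2R,4aS,5S,8aR)-4a-methyl-8-oxo-5-{[2,4,6-tris(methoxymethoxy)phenyl]methyl}decahydronaphthalene-2-carbonitrile (trans-fused, 5α-H; 7β-nitrile drawn) | N#C[C@@H]1CC[C@@]2(C)[C@H](Cc3c(OCOC)cc(OCOC)cc3OCOC)CCC(=O)[C@@H]2C1 | intermediate
22 | (2R,4aS,5S,8aS)-4a-methyl-8-methylidene-5-{[2,4,6-tris(methoxymethoxy)phenyl]methyl}decahydronaphthalene-2-carbonitrile (trans-fused) | N#C[C@@H]1CC[C@@]2(C)[C@H](Cc3c(OCOC)cc(OCOC)cc3OCOC)CCC(=C)[C@@H]2C1 | intermediate
23 | (2R,4aS,5S,8R,8aR)-8-hydroperoxy-4a,8-dimethyl-5-{[2,4,6-tris(methoxymethoxy)phenyl]methyl}decahydronaphthalene-2-carbonitrile | N#C[C@@H]1CC[C@@]2(C)[C@H](Cc3c(OCOC)cc(OCOC)cc3OCOC)CC[C@@](C)(OO)[C@@H]2C1 | intermediate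
24 | (2R,4aS,5S,8R,8aR)-8-hydroxy-4a,8-dimethyl-5-{[2,4,6-tris(methoxymethoxy)phenyl]methyl}decahydronaphthalene-2-carbonitrile (4α-OH in eudesmane terms) | N#C[C@@H]1CC[C@@]2(C)[C@H](Cc3c(OCOC)cc(OCOC)cc3OCOC)CC[C@@](C)(O)[C@@H]2C1 | intermediate
25 | dilithium salt (N-lithio ketimine, lithium alkoxide) from 24 and methyllithium | [Li]N=C(C)[C@@H]1CC[C@@]2(C)[C@H](Cc3c(OCOC)cc(OCOC)cc3OCOC)CC[C@@](C)(O[Li])[C@@H]2C1 | intermediate
26 | 1-[(2R,4aS,5S,8R,8aR)-8-hydroxy-4a,8-dimethyl-5-{[2,4,6-tris(methoxymethoxy)phenyl]methyl}decahydronaphthalen-2-yl]ethan-1-one | CC(=O)[C@@H]1CC[C@@]2(C)[C@H](Cc3c(OCOC)cc(OCOC)cc3OCOC)CC[C@@](C)(O)[C@@H]2C1 | intermediate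
27 | (1R,4S,4aS,7R,8aR)-1,4a-dimethyl-7-(prop-1-en-2-yl)-4-{[2,4,6-tris(methoxymethoxy)phenyl]methyl}decahydronaphthalen-1-ol | C=C(C)[C@@H]1CC[C@@]2(C)[C@H](Cc3c(OCOC)cc(OCOC)cc3OCOC)CC[C@@](C)(O)[C@@H]2C1 | intermediate
28 | N-methoxy-N,3-dimethylbutanamide | CON(C)C(=O)CC(C)C | starting material
29 | lithium alkoxide of 27 lithiated at one free aryl position | C=C(C)[C@@H]1CC[C@@]2(C)[C@H](Cc3c(OCOC)cc(OCOC)c([Li])c3OCOC)CC[C@@](C)(O[Li])[C@@H]2C1 | intermediate
30 | dilithium salt of the DMF adduct (aryl-CH(OLi)NMe2, lithium alkoxide) | C=C(C)[C@@H]1CC[C@@]2(C)[C@H](Cc3c(OCOC)cc(OCOC)c(C(O[Li])N(C)C)c3OCOC)CC[C@@](C)(O[Li])[C@@H]2C1 | intermediate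
31 | 30 lithiated at the last free aryl position | C=C(C)[C@@H]1CC[C@@]2(C)[C@H](Cc3c(OCOC)c([Li])c(OCOC)c(C(O[Li])N(C)C)c3OCOC)CC[C@@](C)(O[Li])[C@@H]2C1 | intermediate
32 | 3-{[(1S,4R,4aR,6R,8aS)-4-hydroxy-4,8a-dimethyl-6-(prop-1-en-2-yl)decahydronaphthalen-1-yl]methyl}-2,4,6-tris(methoxymethoxy)-5-(3-methylbutanoyl)benzaldehyde | C=C(C)[C@@H]1CC[C@@]2(C)[C@H](Cc3c(OCOC)c(C(=O)CC(C)C)c(OCOC)c(C=O)c3OCOC)CC[C@@](C)(O)[C@@H]2C1 | intermediate
33 | 2,4,6-trihydroxy-3-{[(1S,4R,4aR,6R,8aS)-4-hydroxy-4,8a-dimethyl-6-(prop-1-en-2-yl)decahydronaphthalen-1-yl]methyl}-5-(3-methylbutanoyl)benzaldehyde | C=C(C)[C@@H]1CC[C@@]2(C)[C@H](Cc3c(O)c(C=O)c(O)c(C(=O)CC(C)C)c3O)CC[C@@](C)(O)[C@@H]2C1 | target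

**Step count and risks**

Total steps: 14. Longest linear sequence: 14 (from phloroglucinol).

Steps most likely to fail:

1. Step 8. The α-cyano carbanion may be protonated by the C3 methylene of the newly formed ketone, or add a second acrylonitrile, before it reaches the iodide; the ring-fusion equilibration may also stop short. Fallback (the two bonds made separately with the ketone masked): starting from 16, the fluoride-triggered Michael addition is quenched with acetic acid at −78 °C to give the open-chain iodo keto nitrile F1. Its ketone is masked as the 1,3-dioxolane F2 (1,2-bis(trimethylsilyloxy)ethane, catalytic TMSOTf, CH2Cl2, −78 °C). LDA in THF/DMPU then generates only the nitrile anion, which closes ring B to the ketal nitrile F3. PPTS in wet acetone removes the ketal to give 20, and NaOMe/MeOH equilibrates C5, returning to the route at 21.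

2. Step 10. Oxygen trapping of the C4 radical may show poor facial selectivity, or the alkene may isomerize or be reduced. Fallback (ionic route through the epoxide): starting from 22, dimethyldioxirane should epoxidize the exocyclic alkene from the α face to give spiro-epoxide F4. MeLi followed by mild acid and methoxide converts the nitrile into epoxy methyl ketone F5. Wittig methylenation gives isopropenyl epoxide F6, and LiAlH4 opens the epoxide at its CH2 carbon to give the 4α-alcohol, returning to the route at 27.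

3. Step 13. The second lithiation may be incomplete, or butyllithium may attack the masked aldehyde, giving mixtures. Fallback (oxidation-level relay instead of in situ masking): starting from 27, lithiation (n-BuLi, TMEDA) and addition to 3-methylbutanal gives benzylic alcohol F7. A second lithiation, with both alkoxides as spectators, and DMF gives hydroxy aldehyde F8. Dess–Martin periodinane (NaHCO3 buffer) oxidises the benzylic alcohol to the ketone, returning to the route at 32.

**Further compounds**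

F1 | step 8 | 3-[(1S,2S,3S)-2-(2-iodoethyl)-2-methyl-6-oxo-3-{[2,4,6-tris(methoxymethoxy)phenyl]methyl}cyclohexyl]propanenitrile (kinetic C5 epimer drawn) | ICC[C@@]1(C)[C@H](Cc2c(OCOC)cc(OCOC)cc2OCOC)CCC(=O)[C@H]1CCC#N
F2 | step 8 | 1,3-dioxolane ketal of F1 | ICC[C@@]1(C)[C@H](Cc2c(OCOC)cc(OCOC)cc2OCOC)CCC3(OCCO3)[C@H]1CCC#N
F3 | step 8 | 1,3-dioxolane ketal of cis-fused keto nitrile 20 | N#C[C@@H]1CC[C@@]2(C)[C@H](Cc3c(OCOC)cc(OCOC)cc3OCOC)CCC4(OCCO4)[C@H]2C1
F4 | step 10 | 4α,15-epoxide of 22 (spiro-oxirane, oxygen on the α face) | N#C[C@@H]1CC[C@@]2(C)[C@H](Cc3c(OCOC)cc(OCOC)cc3OCOC)CC[C@@]4(OC4)[C@@H]2C1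
F5 | step 10 | 7β-acetyl 4α,15-epoxide | CC(=O)[C@@H]1CC[C@@]2(C)[C@H](Cc3c(OCOC)cc(OCOC)cc3OCOC)CC[C@@]4(OC4)[C@@H]2C1
F6 | step 10 | 7β-isopropenyl 4α,15-epoxide | C=C(C)[C@@H]1CC[C@@]2(C)[C@H](Cc3c(OCOC)cc(OCOC)cc3OCOC)CC[C@@]4(OC4)[C@@H]2C1
F7 | step 13 | benzylic alcohol from 27 and 3-methylbutanal (carbinol epimers) | C=C(C)[C@@H]1CC[C@@]2(C)[C@H](Cc3c(OCOC)cc(OCOC)c(C(O)CC(C)C)c3OCOC)CC[C@@](C)(O)[C@@H]2C1
F8 | step 13 | formylated benzylic alcohol (hydroxy aldehyde) | C=C(C)[C@@H]1CC[C@@]2(C)[C@H](Cc3c(OCOC)c(C=O)c(OCOC)c(C(O)CC(C)C)c3OCOC)CC[C@@](C)(O)[C@@H]2C1
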